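**Plan**

1. Names used: unit 1 is the 7-hydroxychroman on the central ring (ring D); unit 2 is the 3,4-diarylchroman with benzo ring A, pyran ring C and catechol ring B. Retrosynthesis cuts, in order: the five O-benzyl groups and the C4 oxygen of unit 1 (held as an achiral isoflavone until the end); ring C of unit 2 at C3–C4 and O1–C2; the carbinol C–C bond between ring A and ring D; the formyl C–C bond on ring D; the isoflavone back to a chalcone (1,2-aryl shift) and its aldol partners.
2. Enabling feature: in unit 2, O1 sits on ring A ortho to C4a, and C4 is a methine between two donor rings (ring A with O7 para; ring D with OMe ortho and O para). C4=C4a–C8a=O1 is therefore a latent, strongly stabilized ortho-quinone methide, and C2 (bound to O1) with C3 (bearing ring B) is the latent enamine of an arylacetaldehyde.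
3. Forward order: the pyranone ring of unit 1 is closed first (steps 1–2); ring D is formylated and ring A is attached by ortho-hydroxyalkylation (steps 3–4); ring B is made as an arylacetaldehyde (steps 5–7); ring C of unit 2 is closed last by the amine-catalysed quinone methide annulation (step 8). Only reductions follow.
4. Helpers and their removal: C2 at the aldehyde (lactol) level, removed by ionic hydrogenation (step 9); the isoflavone oxidation level of unit 1, which deactivates its benzo ring and carries no stereocentre through the earlier steps, removed by transfer hydrogenation and hydrogenolysis (steps 10–11); benzyl ethers (step 11).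
5. Stereochemistry: C3 and C4 of unit 2 come from the (R)-diphenylprolinol silyl ether enamine (face at C3) and its synclinal approach to the (E)-quinone methide (3,4-trans, C4 = S). C3 of unit 1 comes from RuCl[(R,R)-TsDPEN](p-cymene) transfer hydrogenation with dynamic kinetic resolution (cis-(3R,4R)-alcohol), followed by hydrogenolysis of C4–OH.

Key step: step 8

Remark: benzhydrol 9 (racemic carbinol), enol ether 12 (E/Z) and lactol 16 (C2 anomers) are carried as mixtures because these centres are erased later; compounds 1, 2, 7 and 10 are taken to be commercially available.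

**Step 1**
Reactants: 1 1-[4-(benzyloxy)-2-hydroxyphenyl]ethan-1-one; 2 2-(benzyloxy)-4-methoxybenzaldehyde
Product: 3 (E)-1-[4-(benzyloxy)-2-hydroxyphenyl]-3-[2-(benzyloxy)-4-methoxyphenyl]prop-2-en-1-one
Conditions: KOH (50% aq), EtOH, rt; then dilute HCl
Reagents that add atoms: none
Why: Claisen–Schmidt aldol condensation, in which the potassium enolate of the 2-hydroxyacetophenone adds to the non-enolisable aldehyde and E1cB dehydration gives the conjugated (E)-enone while both benzyl ethers are inert to hydroxide.

**Step 2**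
Reactants: 3 (E)-1-[4-(benzyloxy)-2-hydroxyphenyl]-3-[2-(benzyloxy)-4-methoxyphenyl]prop-2-en-1-one
Product: 5 7-(benzyloxy)-3-[2-(benzyloxy)-4-methoxyphenyl]-4H-chromen-4-one, via dimethyl acetal 4 (not isolated)
Conditions: Tl(NO3)3·3H2O (1.2 equiv), MeOH/HC(OMe)3, rt; filter; then 10% aq HCl, 60 °C
Reagents that add atoms: none
Why: Oxidative 1,2-aryl migration of a 2'-hydroxychalcone by trivalent thallium (the laboratory counterpart of the biosynthetic flavonoid-to-isoflavonoid aryl shift), in which methanol adds to the Tl-activated alkene, the electron-rich 2-benzyloxy-4-methoxyphenyl group moves from the β- to the α-carbon as thallium leaves, and acid then closes the pyranone ring by attack of the phenol on the acetal carbon with loss of two molecules of methanol.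

**Step 3**
Reactants: 5 7-(benzyloxy)-3-[2-(benzyloxy)-4-methoxyphenyl]-4H-chromen-4-one
Product: 6 4-(benzyloxy)-5-[7-(benzyloxy)-4-oxo-4H-chromen-3-yl]-2-methoxybenzaldehyde
Conditions: POCl3 (3 equiv), DMF, 0 → 70 °C; then aq NaOAc
Reagents that add atoms: N,N-dimethylformamide CN(C)C=O; water O
Why: Vilsmeier–Haack formylation, in which the chloroiminium ion should attack the one doubly activated and unhindered carbon of the molecule (para to the benzyloxy and ortho to the methoxy group of the pendant aryl ring) because the benzo ring of the chromone is deactivated by the conjugated carbonyl group.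

**Step 4**
Reactants: 6 4-(benzyloxy)-5-[7-(benzyloxy)-4-oxo-4H-chromen-3-yl]-2-methoxybenzaldehyde; 7 3-(benzyloxy)phenol
Product: 9 7-(benzyloxy)-3-[2-(benzyloxy)-5-{[4-(benzyloxy)-2-hydroxyphenyl](hydroxy)methyl}-4-methoxyphenyl]-4H-chromen-4-one (racemic carbinol), via bromomagnesium phenoxide 8 (not isolated)
Conditions: 7, EtMgBr (1.0 equiv), Et2O, 0 °C; switch solvent to toluene; then 6 (0.9 equiv), rt; aq NH4Cl
Reagents that add atoms: none
Why: Casiraghi ortho-specific hydroxyalkylation, in which the aldehyde is bound to the magnesium of the phenoxide and is attacked through a six-membered chelate by the ortho carbon lying para to the benzyloxy group (the other ortho carbon is flanked by two oxygens), giving the 2-hydroxybenzhydrol directly with its phenol free and a carbinol centre that is erased in step 8.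

**Step 5**
Reactants: 10 2,3-dihydroxy-4-methoxybenzaldehyde
Product: 11 2,3-bis(benzyloxy)-4-methoxybenzaldehyde
Conditions: BnBr (2.4 equiv), K2CO3 (3 equiv), DMF, 60 °C
Reagents that add atoms: benzyl bromide BrCc1ccccc1
Why: Williamson ether synthesis, in which both phenoxides displace bromide from benzyl bromide (SN2) so that ring B carries the same hydrogenolysable protection as the rest of the molecule.

**Step 6**
Reactants: 11 2,3-bis(benzyloxy)-4-methoxybenzaldehyde
Product: 12 2,3-bis(benzyloxy)-4-methoxy-1-(2-methoxyethenyl)benzene (E/Z mixture)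
Conditions: Ph3P(CH2OMe)Cl (1.5 equiv), KOtBu (1.4 equiv), THF, 0 °C → rt
Reagents that add atoms: (methoxymethyl)triphenylphosphonium chloride COC[P+](c1ccccc1)(c1ccccc1)c1ccccc1.[Cl-]
Why: Wittig methoxymethylenation of the aryl aldehyde gives the one-carbon-homologated enol ether, whose alkene geometry does not matter because the next step hydrolyses it.

**Step 7**
Reactants: 12 2,3-bis(benzyloxy)-4-methoxy-1-(2-methoxyethenyl)benzene
Product: 13 2-[2,3-bis(benzyloxy)-4-methoxyphenyl]acetaldehyde
Conditions: 2 M aq HCl, THF, 50 °C; used at once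
Reagents that add atoms: water O
Why: Acid-catalysed enol ether hydrolysis (C-protonation, hydration of the oxocarbenium ion, loss of methanol) should release the arylacetaldehyde without touching the benzyl ethers, and the aldehyde is used immediately because arylacetaldehydes self-condense on storage.

**Step 8**
Reactants: 9 7-(benzyloxy)-3-[2-(benzyloxy)-5-{[4-(benzyloxy)-2-hydroxyphenyl](hydroxy)methyl}-4-methoxyphenyl]-4H-chromen-4-one; 13 2-[2,3-bis(benzyloxy)-4-methoxyphenyl]acetaldehyde
Product: 16 7-(benzyloxy)-3-{2-(benzyloxy)-5-[(3R,4S)-7-(benzyloxy)-3-[2,3-bis(benzyloxy)-4-methoxyphenyl]-2-hydroxy-3,4-dihydro-2H-chromen-4-yl]-4-methoxyphenyl}-4H-chromen-4-one (3,4-trans; C2 anomers), via ortho-quinone methide 14 (not isolated), via hydroxyaryl aldehyde 15 (not isolated)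
Conditions: (R)-2-[diphenyl(trimethylsilyloxy)methyl]pyrrolidine (20 mol%), 4-nitrobenzoic acid (20 mol%), 13 (2.5 equiv, added slowly), CHCl3, rt
Reagents that add atoms: none
Why: The acid cocatalyst dehydrates benzhydrol 9 to ortho-quinone methide 14, which is stabilized by the ortho-methoxy/para-benzyloxy aryl group on its methide carbon and by the para-benzyloxy group of its dienone ring, while aldehyde 13 condenses with the pyrrolidine to an (E)-enamine whose β-carbon adds to the methide carbon (C3–C4 bond, ring A rearomatized) before iminium hydrolysis gives aldehyde 15 and returns the catalyst. The closest known reaction type is the diarylprolinol silyl ether catalysed formal [4+2] annulation of aldehydes with ortho-quinone methides generated in situ, which gives trans-3,4-disubstituted chroman-2-ols and is related to the enamine Michael addition to nitroalkenes and to the SN1-type α-alkylation of aldehydes with benzhydrols. Ring C is completed by 6-exo-trig addition of the liberated phenol oxygen O1 to the aldehyde carbon C2 (hemiacetal), so that C3–C4 and O1–C2 are both made in this step. C3 is set by the catalyst, whose diphenyl(silyloxy)methyl group blocks one face of the s-trans (E)-enamine, and C4 by the synclinal approach of that enamine to the (E)-quinone methide with the dienone oxygen near the enamine nitrogen; by analogy with the syn-selective nitroalkene additions of this catalyst class, the (R)-catalyst should give the (2R,3S)-aldehyde and hence the (3R,4S)-trans lactol, and because C3 can still epimerize through 15 while C4 is fixed, the trans-diequatorial isomer is also the thermodynamic one. The step needs chemoselectivity for the quinone methide over the isoflavone enone and over aldehyde self-condensation, and a single quinone methide geometry; these should be secured by the far higher electrophilicity of the methide carbon compared with the hindered vinylogous-ester C2 of the 3-arylchromone, by slow addition of excess 13, and by allylic strain that keeps the aryl group of 14 anti to the carbonyl group.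

**Step 9**
Reactants: 16 the (3R,4S)-chroman-2-ol from step 8
Product: 17 7-(benzyloxy)-3-{2-(benzyloxy)-5-[(3R,4S)-7-(benzyloxy)-3-[2,3-bis(benzyloxy)-4-methoxyphenyl]-3,4-dihydro-2H-chromen-4-yl]-4-methoxyphenyl}-4H-chromen-4-one
Conditions: Et3SiH (5 equiv), BF3·OEt2 (3 equiv), CH2Cl2, −78 → −30 °C
Reagents that add atoms: none
Why: Ionic hydrogenation of the lactol (Lewis-acid ionization to the cyclic aryloxycarbenium ion, then hydride transfer from the silane) should remove the C2 oxygen with the ring closed and C3 and C4 untouched, because this very electrophilic ion is captured by hydride faster than it loses the C3 proton and the BF3-complexed chromone is much less electrophilic at low temperature.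

**Step 10**
Reactants: 17 the (3R,4S)-chroman carrying the isoflavone
Product: 19 (3R,4R)-7-(benzyloxy)-3-{2-(benzyloxy)-5-[(3R,4S)-7-(benzyloxy)-3-[2,3-bis(benzyloxy)-4-methoxyphenyl]-3,4-dihydro-2H-chromen-4-yl]-4-methoxyphenyl}-3,4-dihydro-2H-chromen-4-ol (3,4-cis), via isoflavanone 18 (not isolated)
Conditions: RuCl[(R,R)-TsDPEN](p-cymene) (5 mol%), HCO2H/Et3N (5:2), EtOAc, 40 °C
Reagents that add atoms: none
Why: Noyori–Ikariya asymmetric transfer hydrogenation with dynamic kinetic resolution, in which the ruthenium hydride first reduces the chromone C2=C3 bond to isoflavanone 18, C3 of 18 epimerizes rapidly through the enol in the presence of Et3N, and the (R,R)-catalyst reduces the ketone of the matched epimer to the (4R)-alcohol with the aryl group cis, so that C3 of unit 1 becomes R under catalyst control irrespective of the remote stereocentres.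

**Step 11**
Reactants: 19 the cis-(3R,4R)-chroman-4-ol from step 10
Product: 20 (3R,4S)-3-(2,3-dihydroxy-4-methoxyphenyl)-4-{4-hydroxy-5-[(3R)-7-hydroxy-3,4-dihydro-2H-chromen-3-yl]-2-methoxyphenyl}-3,4-dihydro-2H-chromen-7-ol
Conditions: H2 (3 atm), 10% Pd/C, THF/MeOH, rt
Reagents that add atoms: none
Why: Catalytic hydrogenolysis on palladium should cleave the five benzyl ethers and the electron-rich benzylic C4–OH bond of unit 1 (C4 becomes CH2) while the three stereocentres, none of which lies on a benzylic C–O bond, stay unchanged.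

**Compound list**

1 | 1-[4-(benzyloxy)-2-hydroxyphenyl]ethan-1-one | CC(=O)c1ccc(OCc2ccccc2)cc1O | starting material
2 | 2-(benzyloxy)-4-methoxybenzaldehyde | COc1ccc(C=O)c(OCc2ccccc2)c1 | starting material
3 | (E)-1-[4-(benzyloxy)-2-hydroxyphenyl]-3-[2-(benzyloxy)-4-methoxyphenyl]prop-2-en-1-one | O=C(/C=C/c1ccc(OC)cc1OCc1ccccc1)c1ccc(OCc2ccccc2)cc1O | intermediate
4 | 1-[4-(benzyloxy)-2-hydroxyphenyl]-2-[2-(benzyloxy)-4-methoxyphenyl]-3,3-dimethoxypropan-1-one (racemic) | COC(OC)C(C(=O)c1ccc(OCc2ccccc2)cc1O)c1ccc(OC)cc1OCc1ccccc1 | intermediate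
5 | 7-(benzyloxy)-3-[2-(benzyloxy)-4-methoxyphenyl]-4H-chromen-4-one | COc1ccc(-c2coc3cc(OCc4ccccc4)ccc3c2=O)c(OCc2ccccc2)c1 | intermediate
6 | 4-(benzyloxy)-5-[7-(benzyloxy)-4-oxo-4H-chromen-3-yl]-2-methoxybenzaldehyde | COc1cc(OCc2ccccc2)c(-c2coc3cc(OCc4ccccc4)ccc3c2=O)cc1C=O | intermediate
7 | 3-(benzyloxy)phenol | Oc1cccc(OCc2ccccc2)c1 | starting material
8 | bromomagnesium 3-(benzyloxy)phenoxide | Br[Mg]Oc1cccc(OCc2ccccc2)c1 | intermediate
9 | 7-(benzyloxy)-3-[2-(benzyloxy)-5-{[4-(benzyloxy)-2-hydroxyphenyl](hydroxy)methyl}-4-methoxyphenyl]-4H-chromen-4-one (racemic carbinol) | COc1cc(OCc2ccccc2)c(-c2coc3cc(OCc4ccccc4)ccc3c2=O)cc1C(O)c1ccc(OCc2ccccc2)cc1O | intermediate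
10 | 2,3-dihydroxy-4-methoxybenzaldehyde | COc1ccc(C=O)c(O)c1O | starting material
11 | 2,3-bis(benzyloxy)-4-methoxybenzaldehyde | COc1ccc(C=O)c(OCc2ccccc2)c1OCc1ccccc1 | intermediate
12 | 2,3-bis(benzyloxy)-4-methoxy-1-(2-methoxyethenyl)benzene (E/Z mixture) | COC=Cc1ccc(OC)c(OCc2ccccc2)c1OCc1ccccc1 | intermediate
13 | 2-[2,3-bis(benzyloxy)-4-methoxyphenyl]acetaldehyde | O=CCc1ccc(OC)c(OCc2ccccc2)c1OCc1ccccc1 | intermediate
14 | 7-(benzyloxy)-3-[2-(benzyloxy)-5-{(E)-[4-(benzyloxy)-6-oxocyclohexa-2,4-dien-1-ylidene]methyl}-4-methoxyphenyl]-4H-chromen-4-one (ortho-quinone methide) | COc1cc(OCc2ccccc2)c(-c2coc3cc(OCc4ccccc4)ccc3c2=O)cc1/C=C1\C=CC(OCc2ccccc2)=CC1=O | intermediate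
15 | (2R,3S)-2-[2,3-bis(benzyloxy)-4-methoxyphenyl]-3-[4-(benzyloxy)-2-hydroxyphenyl]-3-{4-(benzyloxy)-5-[7-(benzyloxy)-4-oxo-4H-chromen-3-yl]-2-methoxyphenyl}propanal | COc1cc(OCc2ccccc2)c(-c2coc3cc(OCc4ccccc4)ccc3c2=O)cc1[C@H](c1ccc(OCc2ccccc2)cc1O)[C@@H](C=O)c1ccc(OC)c(OCc2ccccc2)c1OCc1ccccc1 | intermediate
16 | 7-(benzyloxy)-3-{2-(benzyloxy)-5-[(3R,4S)-7-(benzyloxy)-3-[2,3-bis(benzyloxy)-4-methoxyphenyl]-2-hydroxy-3,4-dihydro-2H-chromen-4-yl]-4-methoxyphenyl}-4H-chromen-4-one (C2 anomers) | COc1cc(OCc2ccccc2)c(-c2coc3cc(OCc4ccccc4)ccc3c2=O)cc1[C@@H]1c2ccc(OCc3ccccc3)cc2OC(O)[C@H]1c1ccc(OC)c(OCc2ccccc2)c1OCc1ccccc1 | intermediate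
17 | 7-(benzyloxy)-3-{2-(benzyloxy)-5-[(3R,4S)-7-(benzyloxy)-3-[2,3-bis(benzyloxy)-4-methoxyphenyl]-3,4-dihydro-2H-chromen-4-yl]-4-methoxyphenyl}-4H-chromen-4-one | COc1cc(OCc2ccccc2)c(-c2coc3cc(OCc4ccccc4)ccc3c2=O)cc1[C@@H]1c2ccc(OCc3ccccc3)cc2OC[C@H]1c1ccc(OC)c(OCc2ccccc2)c1OCc1ccccc1 | intermediate
18 | 7-(benzyloxy)-3-{2-(benzyloxy)-5-[(3R,4S)-7-(benzyloxy)-3-[2,3-bis(benzyloxy)-4-methoxyphenyl]-3,4-dihydro-2H-chromen-4-yl]-4-methoxyphenyl}-2,3-dihydro-4H-chromen-4-one (C3 epimers of the chromanone) | COc1cc(OCc2ccccc2)c(C2COc3cc(OCc4ccccc4)ccc3C2=O)cc1[C@@H]1c2ccc(OCc3ccccc3)cc2OC[C@H]1c1ccc(OC)c(OCc2ccccc2)c1OCc1ccccc1 | intermediate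
19 | (3R,4R)-7-(benzyloxy)-3-{2-(benzyloxy)-5-[(3R,4S)-7-(benzyloxy)-3-[2,3-bis(benzyloxy)-4-methoxyphenyl]-3,4-dihydro-2H-chromen-4-yl]-4-methoxyphenyl}-3,4-dihydro-2H-chromen-4-ol | COc1cc(OCc2ccccc2)c([C@@H]2COc3cc(OCc4ccccc4)ccc3[C@@H]2O)cc1[C@@H]1c2ccc(OCc3ccccc3)cc2OC[C@H]1c1ccc(OC)c(OCc2ccccc2)c1OCc1ccccc1 | intermediate
20 | (3R,4S)-3-(2,3-dihydroxy-4-methoxyphenyl)-4-{4-hydroxy-5-[(3R)-7-hydroxy-3,4-dihydro-2H-chromen-3-yl]-2-methoxyphenyl}-3,4-dihydro-2H-chromen-7-ol | COc1cc(O)c([C@@H]2COc3cc(O)ccc3C2)cc1[C@@H]1c2ccc(O)cc2OC[C@H]1c1ccc(OC)c(O)c1O | target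

**Step count and risks**

Total step count: 11. Longest linear sequence: 8 steps (steps 1, 2, 3, 4, 8, 9, 10, 11, from compounds 1 and 2); steps 5–7 form the three-step side branch to aldehyde 13.

Steps most likely to fail:

Step 8. The very stabilized quinone methide may react slowly with a hindered α-aryl enamine, so that self-condensation of the arylacetaldehyde or oligomerization of the quinone methide outruns the C3–C4 bond formation; facial selectivity at C4 may also erode if both quinone methide geometries react. The fallback sets out from 9 and the (E)-isomer of 12 and replaces enamine catalysis by Brønsted-acid catalysis with a neutral, non-enolisable dienophile. A BINOL-derived chiral phosphoric acid such as 3,3'-bis(2,4,6-triisopropylphenyl)-BINOL hydrogen phosphate (10 mol%, toluene, 0 °C; enantiomer of the acid chosen by experiment) would generate 14 and catalyse its inverse-electron-demand hetero-Diels–Alder reaction with the enol ether. The same ring would be closed through C3–C4 and O1–C2, with endo addition of the (E)-alkene expected to give the 3,4-trans 2-methoxychroman acetal F1. The Et3SiH/BF3·OEt2 conditions of step 9 would then reduce the acetal, and the route is rejoined at 17.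

Step 4. The magnesium salt of the product may ionize to the quinone methide and be captured by a second phenoxide (over-arylation to a triarylmethane), the electron-rich aldehyde may convert slowly, and attack at the other ortho carbon may compete. The fallback sets out from 6 and 7 and uses a boron template instead of the magnesium phenoxide. PhB(OH)2 with catalytic propionic acid in toluene at reflux with removal of water (Nagata ortho-hydroxyalkylation) would deliver the aldehyde to the ortho carbon within a mixed boronate and trap the product as the cyclic phenylboronate (4H-1,3,2-benzodioxaborinine) F2, which cannot ionize further. Transesterification with propane-1,3-diol (THF, rt) would release the diol, and the route is rejoined at 9.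

Step 9. The oxocarbenium ion may lose the C3 proton to give a 4H-chromene that is re-protonated without control, which would scramble C3; partial reduction of the Lewis-acid-complexed chromone is a second possible loss. The fallback sets out from 16 and avoids any cation at C2. PhOC(S)Cl, pyridine and DMAP in CH2Cl2 would convert the lactol into the anomeric O-phenyl thionocarbonate F3. Bu3SnH with AIBN in toluene at 80 °C (Barton–McCombie deoxygenation through the C2 α-oxy radical) would then replace the C2 oxygen by hydrogen with the ring closed, and the route is rejoined at 17.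

**Further compounds**

F1 | step 8 | 7-(benzyloxy)-3-{2-(benzyloxy)-5-[(3R,4S)-7-(benzyloxy)-3-[2,3-bis(benzyloxy)-4-methoxyphenyl]-2-methoxy-3,4-dihydro-2H-chromen-4-yl]-4-methoxyphenyl}-4H-chromen-4-one | COc1cc(OCc2ccccc2)c(-c2coc3cc(OCc4ccccc4)ccc3c2=O)cc1[C@@H]1c2ccc(OCc3ccccc3)cc2OC(OC)[C@H]1c1ccc(OC)c(OCc2ccccc2)c1OCc1ccccc1
F2 | step 4 | 7-(benzyloxy)-3-{2-(benzyloxy)-5-[7-(benzyloxy)-2-phenyl-4H-1,3,2-benzodioxaborinin-4-yl]-4-methoxyphenyl}-4H-chromen-4-one (racemic) | COc1cc(OCc2ccccc2)c(-c2coc3cc(OCc4ccccc4)ccc3c2=O)cc1C1OB(c2ccccc2)Oc2cc(OCc3ccccc3)ccc21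
F3 | step 9 | O-{(3R,4S)-7-(benzyloxy)-4-{4-(benzyloxy)-5-[7-(benzyloxy)-4-oxo-4H-chromen-3-yl]-2-methoxyphenyl}-3-[2,3-bis(benzyloxy)-4-methoxyphenyl]-3,4-dihydro-2H-chromen-2-yl} O-phenyl carbonothioate | COc1cc(OCc2ccccc2)c(-c2coc3cc(OCc4ccccc4)ccc3c2=O)cc1[C@@H]1c2ccc(OCc3ccccc3)cc2OC(OC(=S)Oc2ccccc2)[C@H]1c1ccc(OC)c(OCc2ccccc2)c1OCc1ccccc1
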